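- We follow the vessel in fractions of the charge and ask at each stage what is left, not what is made.

| flask | starting material | reagent | second substrate | protic impurity | temperature | remark | time |
|---|---|---|---|---|---|---|---|
| north | 0.20 M | 0.55 equiv (fed, over 2.5 min) | 0.50 equiv | 4 mM | −15 °C | run made earlier |  |
| south | 0.20 M | 2.2 equiv (fed, over 2.5 min) | 0.50 equiv | 4 mM | −4 °C | run made earlier |  |
| west | 0.30 M | 1.1 equiv (fed, over 2.5 min) | 0.50 equiv | 4 mM | −15 °C | run made earlier |  |
| green | 0.20 M | 1.10 equiv (fed, over 2.5 min) | 0.500 equiv | 4.00 mM |  | at −20 °C until 30 s, from then on at 0 °C | 2.5 min |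
| amber | 0.20 M | 1.10 equiv (fed, over 2.5 min) | 0.500 equiv | 4.00 mM |  | at 0 °C throughout | 5.0 min |

north run (percent of the starting material charged)

| time / min | target / % | cross product / % | starting material / % |
|---|---|---|---|
| 0.200 | 0.2 | 47.9 | 51.2 |
| 0.333 | 3.8 | 48.5 | 47.7 |
| 0.500 | 5.3 | 48.2 | 47.3 |
| 0.667 | 8.5 | 50.2 | 45.0 |
| 1.00 | 11.2 | 48.1 | 39.6 |
| 1.50 | 16.4 | 48.3 | 35.7 |
| 2.50 | 24.9 | 50.9 | 26.3 |

south run (percent of the starting material charged)

| time / s | target / % | cross product / % | starting material / % |
|---|---|---|---|
| 10.0 | 4.0 | 47.0 | 49.1 |
| 12.0 | 4.3 | 48.4 | 48.7 |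
| 20.0 | 8.7 | 49.3 | 43.9 |
| 25.0 | 10.7 | 46.8 | 42.2 |
| 40.0 | 17.4 | 46.8 | 38.6 |
| 50.0 | 21.6 | 47.4 | 32.5 |
| 60.0 | 21.1 | 47.0 | 29.8 |

west run (percent of the starting material charged)

| time / min | target / % | cross product / % | starting material / % |
|---|---|---|---|
| 0.200 | 3.3 | 48.1 | 47.9 |
| 0.667 | 14.8 | 48.0 | 35.9 |
| 1.33 | 29.1 | 48.5 | 23.3 |
| 2.00 | 37.1 | 49.6 | 16.1 |
| 2.50 | 39.9 | 47.2 | 11.3 |

(scatter of a reading: 1 percentage point)



1. the winner by share of target in all that became target or cross product; "neither" if no more than 2 percentage points parts them (green / amber / neither)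
2. share of target in all that became target or cross product, green
3. share of target in all that became target or cross product, amber

- First instants: the north run already reads 47.9% of cross product at 0.200 min, against 0.50 equiv of second substrate charged. Cross product readings then scatter about that level, and the last readings of the three runs average 48.4%. We expect this in green and amber too, which leaves a pool of 51.6% of the starting material open to target.
- Middle: target climbs as reagent comes in; the west run reads 14.8% at 0.667 min and 39.9% at 2.50 min.
- End: in the west run, 0.701 equiv of reagent has not become target, yet 11.3% of starting material remains. We read this as a balance (an equilibrium), where the forecast reads lost reagent.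
- Our measure is target over starting material left, per mol/L of reagent fed that has not become target. The west run gives 16.8 L mol⁻¹ and the north run 15.7 L mol⁻¹, from different charges at −15 °C, and their scatter does not part these readings.
- The south run, 60.0 s into its feed at −4 °C, reads 5.29 L mol⁻¹. Carrying the fall from the west run's reading to this lower one on to 0 °C gives our estimate of the standing constant 3.48 L mol⁻¹.
- In fractions, the part of the pool left is one over one plus the constant times 0.20 M times the free reagent in equivalents. Solved with 1.10 equiv of reagent, this gives target 19.9% and a share of 29.1%.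
- Green spends 2.00 min at 0 °C, longer than its cold 30 s, and at −15 °C the measure came out alike from two different charges at the end of the feed, which we read as balance by then. So we give green and amber that same share, and neither wins.
- The forecast gives green 34.5% (29% to 41%) and amber 30.5% (25% to 37%), and names green, “which favours the cold start”.
- The simulation gives green 31.3% and amber 31.0%, so the verdict is neither. Starting material ends at 31.3% in green and 30.7% in amber. With amber's free reagent at 80% of its charge, the standing constant leaves 62.0% of a pool of 52.2%, which is 32.4% of the starting material; amber holds 30.7%.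

    second substrate + reagent → second product (k = 2.40 L mol⁻¹ s⁻¹, Ea = 46.0 kJ mol⁻¹)
    starting material + second substrate → cross product (k = 1.80 L mol⁻¹ s⁻¹, Ea = 35.0 kJ mol⁻¹)
    starting material + reagent ⇌ target (K = 31.0 L mol⁻¹, k = 0.570 L mol⁻¹ s⁻¹, Ea = 47.0 kJ mol⁻¹, ΔH = −59.0 kJ mol⁻¹)
    second substrate + protic impurity → quenched substrate (k = 2.10 L mol⁻¹ s⁻¹, Ea = 50.0 kJ mol⁻¹)
    (constants at −20 °C)

- Take amber with 0.200 equiv of second substrate. Keeping the same small gap below the charge, cross product should be 18.4%, and the standing constant then gives target 29.3% and a share of 61.4%.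
- The simulation gives that flask 62.0%, with cross product 19.1% and starting material 49.7%.

The numbers in the tables were computed from invented constants, noise included.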